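**Retrosynthetic overview**
- C2–C3: the acetic acid arm is added last. A bis-silyl ketene acetal attacks axially on the 1,2-dioxan-3-ylium ion released from a 3-methoxy-1,2-dioxane.
- O–C6, the only ring (made in the second-last step): a new catalytic asymmetric 6-exo closure of a hydroperoxy acetal onto an acyclic methylidene group. The O–O unit comes from H2O2.
- C5–C6, the skeleton-forming key step: a 1,2-metallate shift of C5 from boron to C6 (Shapiro vinyllithium plus a beta-chiral pinacol boronate, Zweifel olefination).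
- C8 and C12: two rounds of alkyne hydroboration and Rh-catalysed asymmetric 1,4-addition to pent-3-en-2-one, with a methyl ketone to alkyne conversion between them.
- C4: CuH-catalysed asymmetric hydroboration of methacrolein dimethyl acetal.

Numbering used below: C1 = CO2H, C3/C4/C5/C6 = ring carbons, C7 to C14 = side chain, C14 carries the phenyl group. The target is 3S,4S,6R,8R,12S.

Assumption: the BINAP sense follows the usual model (the S ligand delivers the alkenyl group to the alpha-si face of an E-enone). For DTBM-SEGPHOS (step 5) and for the IDPi acid (step 7), the first run settles which enantiomer delivers the drawn configuration.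

**Step 1**
Reactants: 1 ethynylbenzene; 2 (E)-pent-3-en-2-one
Product: 4 (4S,5E)-4-methyl-6-phenylhex-5-en-2-one, via styryl catecholborane 3 (not isolated)
Conditions: catecholborane, neat, 70 °C; then 2, Rh(acac)(C2H4)2 (3 mol%), (R)-BINAP, Et3N, dioxane/H2O 10:1, 100 °C
Reagents that add atoms: none
Why: Syn hydroboration gives the E-alkenylboron, and the Hayashi–Miyaura asymmetric 1,4-addition inserts the enone into the alkenyl–Rh bond on the alpha-re face fixed by (R)-BINAP, which sets C12 as S.

**Step 2**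
Reactants: 4 (4S,5E)-4-methyl-6-phenylhex-5-en-2-one
Product: 6 [(1E,3S)-3-methylhex-1-en-5-yn-1-yl]benzene, via enol phosphate 5 (not isolated)
Conditions: LDA (1.1 equiv), THF, −78 °C; ClP(O)(OEt)2; then LDA (2.3 equiv), −78 °C to rt; H2O
Reagents that add atoms: none
Why: Kinetic enolisation at CH3, O-phosphorylation and LDA-induced elimination of the enol phosphate (methyl ketone to terminal alkyne conversion) leave the stereocentre, which is beta to the carbonyl, untouched.

**Step 3**
Reactants: 6 [(1E,3S)-3-methylhex-1-en-5-yn-1-yl]benzene; 2 (E)-pent-3-en-2-one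
Product: 8 (4R,5E,8S,9E)-4,8-dimethyl-10-phenyldeca-5,9-dien-2-one, via dienyl catecholborane 7 (not isolated)
Conditions: catecholborane (1.05 equiv), 70 °C; then 2 (3 equiv), Rh(acac)(C2H4)2 (3 mol%), (S)-BINAP, Et3N, dioxane/H2O 10:1, 100 °C
Reagents that add atoms: none
Why: Catecholborane reacts with the terminal alkyne in preference to the two internal alkenes, and a second Hayashi–Miyaura 1,4-addition under (S)-BINAP control (alpha-si face) sets C8 as R and keeps the new alkene E.

**Step 4**
Reactants: 8 (4R,5E,8S,9E)-4,8-dimethyl-10-phenyldeca-5,9-dien-2-one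
Product: 9 trisylhydrazone of 8, N'-[(2E,4R,5E,8S,9E)-4,8-dimethyl-10-phenyldeca-5,9-dien-2-ylidene]-2,4,6-tri(propan-2-yl)benzenesulfonohydrazide
Conditions: 2,4,6-triisopropylbenzenesulfonohydrazide, cat. HCl, MeCN, rt
Reagents that add atoms: 2,4,6-triisopropylbenzenesulfonohydrazide, NNS(=O)(=O)c1c(C(C)C)cc(C(C)C)cc1C(C)C
Why: This is an acid-catalysed hydrazone condensation, and the trisyl group blocks ortho-lithiation so that nitrogen is lost at 0 °C in the next step.

**Step 5**
Reactants: 10 3,3-dimethoxy-2-methylprop-1-ene (methacrolein dimethyl acetal)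
Product: 11 2-[(2S)-3,3-dimethoxy-2-methylpropyl]-4,4,5,5-tetramethyl-1,3,2-dioxaborolane
Conditions: HBpin (1.2 equiv), CuCl (3 mol%), DTBM-SEGPHOS (its enantiomer chosen for (S)-11), KOtBu (6 mol%), toluene, rt
Reagents that add atoms: pinacolborane, CC1(C)OBOC1(C)C
Why: In this CuH-catalysed anti-Markovnikov asymmetric hydroboration of a 1,1-disubstituted alkene the ligand distinguishes CH3 from the branched CH(OMe)2 group during hydrocupration and sets C4 as S, and no alkoxy group sits beta to copper, so elimination cannot occur.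

**Step 6**
Reactants: 9 trisylhydrazone of 8; 11 2-[(2S)-3,3-dimethoxy-2-methylpropyl]-4,4,5,5-tetramethyl-1,3,2-dioxaborolane
Product: 15 (2S,6R,7E,10S,11E)-1,1-dimethoxy-2,6,10-trimethyl-4-methylidene-12-phenyldodeca-7,11-diene, via vinyllithium 12 (not isolated), via boronate complex 13 (not isolated), via iodo boronate 14 (not isolated)
Conditions: n-BuLi (2.1 equiv), THF, −78 to 0 °C; 11, −78 °C; I2, THF, −78 °C; NaOMe, MeOH, −78 °C to rt
Reagents that add atoms: none
Why: The Shapiro reaction gives the less substituted vinyllithium, which adds to boron; iodine then triggers the 1,2-metallate shift of C5 from boron to C6 (Zweifel olefination), and methoxide-induced anti elimination of boron and iodine leaves the methylidene group while C4, C8 and C12 are not involved.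

**Step 7**
Reactants: 15 (2S,6R,7E,10S,11E)-1,1-dimethoxy-2,6,10-trimethyl-4-methylidene-12-phenyldodeca-7,11-diene
Product: 17 (4S,6R)-3-methoxy-4,6-dimethyl-6-[(2R,3E,6S,7E)-2,6-dimethyl-8-phenylocta-3,7-dien-1-yl]-1,2-dioxane (both C3 anomers), via hydroperoxy acetal 16 (not isolated)
Conditions: H2O2 (anhydrous, in Et2O, 2 equiv), the appropriate IDPi enantiomer (confined imidodiphosphorimidate Brønsted acid, 3,3'-aryl BINOL backbones, N-triflyl; 5 mol%), CH2Cl2, 0 °C; then 5 Å MS, cyclohexane, 30 °C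
Reagents that add atoms: hydrogen peroxide, OO
Why: Proposed new method: the strong confined acid first exchanges one OMe of the acetal for OOH through the oxocarbenium ion (ordinary acid perhydrolysis of an acetal), then protonates the CH2 terminus of the 1,1-disubstituted alkene while the terminal oxygen of OOH binds C6 in a concerted asynchronous 6-exo closure inside the chiral anion pocket, which distinguishes the emerging CH3 from the CH2R arm and sets C6 as R (matched with the chair preference for an equatorial 4-methyl and long arm); keeping OMe rather than OH at C3 removes the faster five-membered ether closure, a Prins closure would be 5-endo, and the 1,2-disubstituted and styryl alkenes are roughly four orders of magnitude harder to protonate; the closest known reaction types are the IDPi-catalysed asymmetric intramolecular hydroalkoxylation of unactivated 1,1-disubstituted alkenes and the racemic acid- or mercury-mediated cyclisation of unsaturated hydroperoxides.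

**Step 8**
Reactants: 17 (4S,6R)-3-methoxy-4,6-dimethyl-6-[(2R,3E,6S,7E)-2,6-dimethyl-8-phenylocta-3,7-dien-1-yl]-1,2-dioxane
Product: 19 2-[(3S,4S,6R)-4,6-dimethyl-6-[(2R,3E,6S,7E)-2,6-dimethyl-8-phenylocta-3,7-dien-1-yl]-1,2-dioxan-3-yl]acetic acid, via silyl ester 18 (not isolated)
Conditions: CH2=C(OTMS)2 (2 equiv), TMSOTf (20 mol%), CH2Cl2, −78 °C; pH 4 aqueous work-up
Reagents that add atoms: 1,1-bis(trimethylsilyloxy)ethene, C=C(O[Si](C)(C)C)O[Si](C)(C)C
Why: TMSOTf ionises the anomeric OMe to the peroxycarbenium ion, and Mukaiyama-type attack follows the axial trajectory on the half-chair with the 4-methyl and long C6 arm pseudo-equatorial, on the face opposite the axial 6-methyl, which gives the 3,4-cis-3,6-cis product (C3 = S); the silyl ester hydrolyses on work-up, so the beta-peroxy acid never meets base.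

**Compound list**
1 | ethynylbenzene | C#Cc1ccccc1 | starting material
2 | (E)-pent-3-en-2-one | C/C=C/C(C)=O | starting material
3 | 2-[(E)-2-phenylethenyl]-1,3,2-benzodioxaborole | c1ccccc1/C=C/B1Oc2ccccc2O1 | intermediate
4 | (4S,5E)-4-methyl-6-phenylhex-5-en-2-one | C[C@H](/C=C/c1ccccc1)CC(C)=O | intermediate
5 | diethyl (4S,5E)-4-methyl-6-phenylhexa-1,5-dien-2-yl phosphate | C[C@H](/C=C/c1ccccc1)CC(=C)OP(=O)(OCC)OCC | intermediate
6 | [(1E,3S)-3-methylhex-1-en-5-yn-1-yl]benzene | C[C@H](/C=C/c1ccccc1)CC#C | intermediate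
7 | 2-[(1E,4S,5E)-4-methyl-6-phenylhexa-1,5-dien-1-yl]-1,3,2-benzodioxaborole | C[C@H](/C=C/c1ccccc1)C/C=C/B1Oc2ccccc2O1 | intermediate
8 | (4R,5E,8S,9E)-4,8-dimethyl-10-phenyldeca-5,9-dien-2-one | C[C@H](/C=C/c1ccccc1)C/C=C/[C@H](C)CC(C)=O | intermediate
9 | N'-[(2E,4R,5E,8S,9E)-4,8-dimethyl-10-phenyldeca-5,9-dien-2-ylidene]-2,4,6-tri(propan-2-yl)benzenesulfonohydrazide | C[C@H](/C=C/c1ccccc1)C/C=C/[C@H](C)C/C(C)=N/NS(=O)(=O)c1c(C(C)C)cc(C(C)C)cc1C(C)C | intermediate
10 | 3,3-dimethoxy-2-methylprop-1-ene | C=C(C)C(OC)OC | starting material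
11 | 2-[(2S)-3,3-dimethoxy-2-methylpropyl]-4,4,5,5-tetramethyl-1,3,2-dioxaborolane | CC1(C)OB(C[C@H](C)C(OC)OC)OC1(C)C | intermediate
12 | [(4R,5E,8S,9E)-4,8-dimethyl-10-phenyldeca-1,5,9-trien-2-yl]lithium | C[C@H](/C=C/c1ccccc1)C/C=C/[C@H](C)CC([Li])=C | intermediate
13 | lithium [(4R,5E,8S,9E)-4,8-dimethyl-10-phenyldeca-1,5,9-trien-2-yl][(2S)-3,3-dimethoxy-2-methylpropyl](pinacolato)borate | C[C@H](/C=C/c1ccccc1)C/C=C/[C@H](C)CC(=C)[B-]1(C[C@H](C)C(OC)OC)OC(C)(C)C(C)(C)O1.[Li+] | intermediate
14 | 2-[(2S,6R,7E,10S,11E)-4-(iodomethyl)-1,1-dimethoxy-2,6,10-trimethyl-12-phenyldodeca-7,11-dien-4-yl]-4,4,5,5-tetramethyl-1,3,2-dioxaborolane (both epimers at the boron-bearing carbon) | C[C@H](/C=C/c1ccccc1)C/C=C/[C@H](C)CC(CI)(C[C@H](C)C(OC)OC)B1OC(C)(C)C(C)(C)O1 | intermediate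
15 | (2S,6R,7E,10S,11E)-1,1-dimethoxy-2,6,10-trimethyl-4-methylidene-12-phenyldodeca-7,11-diene | C[C@H](/C=C/c1ccccc1)C/C=C/[C@H](C)CC(=C)C[C@H](C)C(OC)OC | intermediate
16 | (2S,6R,7E,10S,11E)-1-hydroperoxy-1-methoxy-2,6,10-trimethyl-4-methylidene-12-phenyldodeca-7,11-diene (both C1 epimers) | C[C@H](/C=C/c1ccccc1)C/C=C/[C@H](C)CC(=C)C[C@H](C)C(OC)OO | intermediate
17 | (4S,6R)-3-methoxy-4,6-dimethyl-6-[(2R,3E,6S,7E)-2,6-dimethyl-8-phenylocta-3,7-dien-1-yl]-1,2-dioxane (both C3 anomers) | C[C@H](/C=C/c1ccccc1)C/C=C/[C@H](C)C[C@]1(C)C[C@H](C)C(OC)OO1 | intermediate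
18 | trimethylsilyl 2-[(3S,4S,6R)-4,6-dimethyl-6-[(2R,3E,6S,7E)-2,6-dimethyl-8-phenylocta-3,7-dien-1-yl]-1,2-dioxan-3-yl]acetate | C[C@H](/C=C/c1ccccc1)C/C=C/[C@H](C)C[C@]1(C)C[C@H](C)[C@H](CC(=O)O[Si](C)(C)C)OO1 | intermediate
19 | 2-[(3S,4S,6R)-4,6-dimethyl-6-[(2R,3E,6S,7E)-2,6-dimethyl-8-phenylocta-3,7-dien-1-yl]-1,2-dioxan-3-yl]acetic acid | C[C@H](/C=C/c1ccccc1)C/C=C/[C@H](C)C[C@]1(C)C[C@H](C)[C@H](CC(=O)O)OO1 | target

**Step count and risks**

Total step count: 8. Longest linear sequence: 7 (steps 1, 2, 3, 4, 6, 7, 8).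

Steps most likely to fail:

Step 7 (the new step). H2O2 and methanol may dampen the acid, the hydroperoxy acetal may dehydrate to the methyl ester, or the facial control at C6 may be weak. The fallback sets out from 15 and comes back at 17, using known chemistry. Compound 15 is perhydrolysed with ethereal H2O2 and catalytic camphorsulfonic acid, and hydroperoxy acetal 16 is isolated. Hg(OAc)2 in CH2Cl2 then closes the ring by intramolecular peroxymercuration to the 6-(acetoxymercuriomethyl)-3-methoxy-1,2-dioxane F1. Alkaline NaBH4 demercurates F1 to 17 together with the 6-epimeric methoxy dioxane F2, which is removed by chromatography. There is no catalyst control here, so about half of the material is lost.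

Step 6. n-BuLi may attack the styryl unit, the vinyllithium may be quenched, or the boronate complex may form incompletely. The fallback sets out from 8 and 11 and comes back at 15, replacing the boronate rearrangement with a Pd cross-coupling. KHMDS and PhNTf2 at −78 °C convert 8 into the kinetic enol triflate F3. KHF2 in aqueous MeOH converts 11 into the potassium alkyltrifluoroborate F4. A B-alkyl Suzuki–Miyaura coupling (PdCl2(dppf), Cs2CO3, THF/H2O, 65 °C) joins F3 and F4 to give 15.

Step 8. The face selectivity next to the 4-methyl group may be low, or the ion may lose a proton at C4. The fallback sets out from 17 and comes back at 19, replacing the cation chemistry with an olefination and conjugate-addition sequence. Aqueous AcOH/THF hydrolyses 17 to the 1,2-dioxan-3-ol F5. Its open hydroperoxy aldehyde form undergoes Horner–Wadsworth–Emmons olefination with trimethyl phosphonoacetate (LiCl, iPr2NEt) to the (E)-hydroperoxy enoate F6. Et2NH in CF3CH2OH closes F6 by intramolecular oxa-Michael addition to the methyl ester F7, and the C3 epimers are separated. LiOH in THF/H2O at 0 °C then gives 19.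

**Further compounds**
F1 | step 7 | (4S)-6-(acetoxymercuriomethyl)-3-methoxy-4-methyl-6-[(2R,3E,6S,7E)-2,6-dimethyl-8-phenylocta-3,7-dien-1-yl]-1,2-dioxane (both C6 epimers) | C[C@H](/C=C/c1ccccc1)C/C=C/[C@H](C)CC1(C[Hg]OC(C)=O)C[C@H](C)C(OC)OO1
F2 | step 7 | (4S,6S)-3-methoxy-4,6-dimethyl-6-[(2R,3E,6S,7E)-2,6-dimethyl-8-phenylocta-3,7-dien-1-yl]-1,2-dioxane | C[C@H](/C=C/c1ccccc1)C/C=C/[C@H](C)C[C@@]1(C)C[C@H](C)C(OC)OO1
F3 | step 6 | (4R,5E,8S,9E)-4,8-dimethyl-10-phenyldeca-1,5,9-trien-2-yl trifluoromethanesulfonate | C[C@H](/C=C/c1ccccc1)C/C=C/[C@H](C)CC(=C)OS(=O)(=O)C(F)(F)F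
F4 | step 6 | potassium [(2S)-3,3-dimethoxy-2-methylpropyl]trifluoroborate | [K+].F[B-](F)(F)C[C@H](C)C(OC)OC
F5 | step 8 | (4S,6R)-4,6-dimethyl-6-[(2R,3E,6S,7E)-2,6-dimethyl-8-phenylocta-3,7-dien-1-yl]-1,2-dioxan-3-ol | C[C@H](/C=C/c1ccccc1)C/C=C/[C@H](C)C[C@]1(C)C[C@H](C)C(O)OO1
F6 | step 8 | methyl (2E,4S,6R,8R,9E,12S,13E)-6-hydroperoxy-4,6,8,12-tetramethyl-14-phenyltetradeca-2,9,13-trienoate | C[C@H](/C=C/c1ccccc1)C/C=C/[C@H](C)C[C@](OO)(C)C[C@H](C)/C=C/C(=O)OC
F7 | step 8 | methyl 2-[(3S,4S,6R)-4,6-dimethyl-6-[(2R,3E,6S,7E)-2,6-dimethyl-8-phenylocta-3,7-dien-1-yl]-1,2-dioxan-3-yl]acetate | C[C@H](/C=C/c1ccccc1)C/C=C/[C@H](C)C[C@]1(C)C[C@H](C)[C@H](CC(=O)OC)OO1
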